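A ratio is my way into this flask: of the starting material that reacts, how much goes to target and how much to homo dimer?

    reagent in the reaction phase ⇌ reagent in the second phase, rate k1*([reagent in the reaction phase] - [reagent in the second phase]/K1) per volume of the first phase (K1 = 2.3, k1 = 0.032 /s)
    starting material + reagent in the reaction phase → target (k2 = 0.097 /M/s)
    2 starting material → homo dimer (k3 = 0.033 /M/s)
    target → over-reaction product (k4 = 0.0090 /s)

starting material 0.40 M; reagent in the second phase 0.360 M; time 20 s; volume of the second phase over the first 0.25

- percentages count the starting material that a species holds: one homo dimer counts as two
- two of one species on the left: rate k times its square, two consumed each time
- in the second phase: reagent in the second phase; everything else is in the first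
- charges count per volume of the first phase; a concentration in a rate is the amount of a species over the volume of its own phase; every rate counts per litre of the first phase
- run time (flask): 20 s

* amount of target at 20 s, in percent of the starting material charged
* part of the starting material charged that has reacted at 20 s

**Charge entry.** I keep the books in fractions of the starting material charged. Less reagent in the second phase is charged than starting material: its charge is 90.0% of the starting material, and that is the most target the charges allow.

**Crossing entry.** At partition the second phase would keep 36.5% of the reagent, and I let it approach that share at 0.0877 /s, leaving the use of reagent by the target step out of this entry. At 20 s that leaves 47.5% of its own charge there, which is 42.8% of the starting material charged. The other 47.2% is what I book as crossed.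

**Fork entry.** I follow one molecule of starting material. Its odds for target against homo dimer are the fork constant 1.47, that is, the target rate constant over twice the dimer rate constant, times reagent in the reaction phase over starting material, both as fractions of the charge. Dimerisation alone leaves 65.4% of the starting material, so I book 34.6% to it. With these entries the odds at 20 s are 1.06, a chance of 0.515. The chance starts at zero, with no reagent in the reaction phase, so I take half of it as the mean, 0.257.

**Closing the books.** Target comes to 12.0% and conversion to 46.5%. I charge nothing to over-reaction, because the half-life of target by that step, 77 s, is long against 20 s. In my books the reaction phase then keeps 35.2% of the starting material charged, and the ledger closes at 90.0%.

**The forecast.** It gives 13% (12% to 14%) and 44.7% (42.5% to 47%), numbers that differ slightly from mine, and says dimerisation “takes most of the conversion and the target stays low”.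

**The flask.** The simulation gives 12.7% of target and 44.8% converted. At 20.0 s this flask holds reagent in the reaction phase equal to 35.9% of the starting material charged, against 55.2% of starting material, so the fork constant gives odds of 0.956, a chance of 0.489. Read at 50 s, the same flask gives odds of 1.95, a chance of 0.661, and the mean of the two chances is 0.575. Between those readings, target and over-reaction product together gained 0.573 of the starting material lost.

The numbers are invented.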